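**Remark on the chemistry:** compounds 1, 3, 10, 11, 21 and 24 are taken as purchased. Locants C1–C6 are those of the cyclohexenone ring of 29 (C1 ketone, C2 nitrogen-bearing, C4 carbinol, C5/C6 epoxide). The alkyne is carried as its trimethylsilyl derivative and the C4 oxygen as a tert-butyldimethylsilyl ether, for the reasons in the first section.

## Structural features

Compound 29 is built on one cyclohex-2-enone ring in which every carbon is functionalised: C1 is the ketone, C2 carries an amide nitrogen, C2=C3 is the enone alkene, C4 is a tertiary carbinol and C5–C6 carry a cis-fused epoxide. The C2 nitrogen bears a (2E,4E,6E)-8-methylnona-2,4,6-trienoyl group. C4 bears an all-E heptatrienamide chain whose nitrogen sits on a 3-hydroxycyclopent-2-enone, a vinylogous acid. The three stereocentres are contiguous (C4 S, C5 S, C6 R), and the C4 hydroxyl lies on the face opposite to the epoxide oxygen. The fragile groups are the α,β-epoxy ketone (base, nucleophiles, hydride), the trans hydroxy epoxide (epoxide migration under base), the two trienes (light, acid), the enamide and the acidic enol. The real difficulty is the fully substituted C4: its oxygen must be set on a defined face relative to C5/C6 while a two-carbon handle for the lower chain is kept, and the sequence must not expose late groups to the reagents that make early ones. The key step uses the fact that C1=O and C4–OH stand 1,4 across C2=C3 while C5 and C6 carry oxygen on the opposite face. That is the pattern left by O–O cleavage of a 1,4-endoperoxide of a 5,6-cis-dioxygenated cyclohexa-1,3-diene, so the diene C1=C2–C3=C4 of 4 takes up dioxygen and the dioxolane on C5/C6 directs the face. The (1S,2S) configuration of 1 has the right absolute sense, because its C–Br carbon becomes C4, its C2 becomes C5 and its C1 becomes C6. A trimethylsilyl alkyne is preferred to a bulkier one because it is lost in the carbonate/methanol that closes the epoxide, whereas a bulkier silane would need a basic fluoride in the presence of the epoxy ketone.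

## Logic of the disconnections

**29 ⇒ 20 + 28.** The single bond between the second and third chain carbon counted from C4 is cut. It joins two alkenes of fixed E geometry, so it can be made by cross-coupling without creating a new stereo-element. The gain is full convergence: the acidic five-membered ring and the most sensitive triene appear only in the last step. The forward coupling must run near room temperature without base, keep both geometries, and tolerate a free tertiary alcohol, an enol and an epoxy ketone.

**20 ⇒ 19 ⇒ 18.** The C–Sn and C–H bonds across the former alkyne are removed, then the O–Si bond at C4 is restored. A terminal alkyne is an inert two-carbon handle, and the silyl ether prevents epoxide migration in basic steps. The demand is syn addition with tin on the terminal carbon, chemoselective against the enone and the epoxy ketone. Desilylation must be non-basic and must come before tin is present.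

**18 ⇒ 15 ⇒ 14.** The C6–O bond of the epoxide is cut so that C5 and C6 each carry a hydroxyl on the same face (17 and 16 are the transient forms), the terminal C–H becomes C–Si, and the diol is closed as a ketal. This exposes the cis-dioxygenated C5/C6 unit that the key step needs. The forward step must turn a cis-diol into an epoxide on the same face, which requires two inversions at one carbon, under conditions the enamide survives.

**14 ⇒ 9 + 13.** The C2–N bond is cut. The whole upper chain then arrives as a primary amide in one step, at an alkenyl iodide that an enone delivers by α-iodination. The coupling must be mild enough for the C(sp)–Si bond and for the ketone with its β-oxygen.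

**9 ⇒ 8 ⇒ 7.** The C2–I bond and the O–Si bond at C4 are removed. This leaves a plain 4-hydroxy enone. Iodination must go to C2 although C3 adjoins a quaternary carbon.

**7 ⇒ 6.** The C1 carbonyl oxygen and the C4 hydroxyl oxygen are rejoined by an O–O bond and C1 regains its hydrogen. A 4-hydroxy enone is the base-induced isomer of a 1,4-endoperoxide. The forward rearrangement must remove the C1 hydrogen only, which is assured because C4 has none.

**6 ⇒ 4 + 5.** The C1–O and C4–O bonds are cut, which opens the peroxide-bridged ring and returns a flat diene and 5. One ring, two bonds and two stereocentres (C1, C4) are removed at once. The forward step needs 5 in its singlet state to add to the face opposite the dioxolane.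

**4 ⇒ 2 + 3 ⇒ 1.** The bond between C4 and the alkyne carbon is cut, then the ketal is opened. This leads to an enantiopure diene diol that is bought, and to a simple alkyne. The coupling must run cold enough that the diene does not dimerise.

**13 ⇒ 12 ⇒ 10 + 11.** The amide C–N bond is exchanged for an ester C–O bond, then the C4=C5 alkene of the trienoate is cut. Both fragments are then simple commercial C6 and C4 units. The olefination must give the new alkene E.

**28 ⇒ 26 + 23; 26 ⇒ 25 ⇒ 24; 23 ⇒ 22 ⇒ 21.** The amide C–N bond is cut (27 is the activated form of 26). The acid is traced through the aldehyde oxidation level to an enolate whose C–O bond becomes the C–Br bond. The amine is traced through a C=N bond to the free methylene of a 1,3-dione. Acylation must end on nitrogen, and the bromodiene must stay E,E.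

## Other disconnections considered

**Alternative 1:** The cut is the ring C–C bond of the cyclopentenone amide A3 (identical with 28) between the nitrogen-bearing carbon and a carbonyl carbon. This opens the ring to the acyclic keto ester A2, the amide of 27 with the aminolevulinate ester salt A1.
- *Forward key step:* a strong alkoxide base makes the ketone enolate at the nitrogen-bearing carbon of A2, which attacks the ester carbonyl (Dieckmann-type closure) to give A3.
- *In favour:* it follows the biosynthetic origin of this ring, A1 is cheap, and the self-condensing free aminodione never appears. A3 would take two steps from 27 against three for steps 14, 15 and 18, so on step economy for this fragment it is better by one step.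
- *Against:* the closure is a 5-(enolendo)-exo-trig process and geometrically strained. The amide N–H is removed first, so a dianion is needed. The other ketone enolate is unproductive. The bromodiene is exposed to a strong base that can eliminate HBr or add in conjugate fashion.
- *Comparison:* it concerns only the lower fragment, so it makes neither the six-membered ring nor any stereocentre and is a possible replacement for three steps rather than a rival to step 3. On mechanism, the chosen acylation of 23 runs under mild conditions where this closure needs strong base on a vinyl bromide.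

**Alternative 2:** The cut removes the C5–C6 bond and the C6–O bond of the epoxide in A5, leading to the acyclic (Z)-enone A4 with a chloromethyl ketone at one end and a quaternary α-silyloxy aldehyde at the other.
- *Forward key step:* base forms the α-chloro enolate, which adds to the aldehyde (6-(enolendo)-exo-trig aldol); the new alkoxide then displaces chloride (3-exo-tet), so ring and epoxide form in one operation.
- *In favour:* A5 already holds the epoxide, the protected carbinol and the alkyne, with no peroxide and no photochemistry. After its key step it would be two steps shorter than the chosen plan, because the diol unmasking and epoxide closure are not needed; on that count it is better.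
- *Against:* A4 needs an enantioenriched quaternary carbinol bearing an alkyne, a (Z)-alkene and an aldehyde, for which there is no chiral-pool source. The (Z)-enone can isomerise to the E form, which cannot cyclise. The anti relation between epoxide and silyloxy group rests on 1,2-induction from a centre whose substituents differ little in size. The aldol is reversible and the product is base-sensitive.
- *Comparison:* the chosen plan takes all three stereocentres from enantiopure 1 through a face-selective cycloaddition of a well-known type, where this one needs an earlier asymmetric step and an untested diastereoselection. Both then need the same C2 iodination and amidation. Overall step economy is about equal once the synthesis of A4 is counted.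

**Alternative 3:** The cut removes two C–C bonds, from C2 and C3 to a five-carbon bridge, so the adduct A8 is traced to the quinone monoketal A6 and cyclopentadiene A7; the norbornene masks the C2=C3 alkene.
- *Forward key step:* a chiral titanium–binaphthol Lewis acid made from Ti(OiPr)2Cl2 directs endo addition of A7 to one enantiotopic alkene face of A6.
- *In favour:* it is catalytic and asymmetric from achiral, cheap materials. The convex shape of A8 would direct both a nucleophilic epoxidation of C5=C6 and the addition of an alkynyl nucleophile to the C4 ketone from the same open face, which gives the anti hydroxy epoxide directly. The epoxide would come in one step instead of two, which is better than the chosen plan, and the face-shielding logic is the equal of the dioxolane.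
- *Against:* one-point binding of a monoketal makes the level of enantioselection uncertain. The retro-Diels–Alder that unmasks C2=C3 needs strong heating next to a tertiary propargylic alcohol and an epoxide, and must precede every polyene. Ketal hydrolysis and the C2 iodination and amidation are still required.
- *Comparison:* the chosen plan starts with assured absolute configuration and unmasks nothing thermally. This one forms C–C bonds where the chosen plan forms C–O bonds. Step counts are expected to be similar.

Key step: step 3

## Route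

**Step 1**
Reactants: 1 (1S,2S)-3-bromocyclohexa-3,5-diene-1,2-diol
Product: 2 (3aS,7aS)-4-bromo-2,2-dimethyl-3a,7a-dihydro-1,3-benzodioxole
Conditions: Me2C(OMe)2, TsOH·H2O (cat.), acetone, 0 °C → rt
Reagents that add atoms: 2,2-dimethoxypropane, COC(C)(C)OC
Why: Acid-catalysed acetonide formation on a cis-1,2-diol; no stereocentre is touched, and the dioxolane stops aromatisation of the diene diol and later shields one face of the diene.

**Step 2**
Reactants: 2 (3aS,7aS)-4-bromo-2,2-dimethyl-3a,7a-dihydro-1,3-benzodioxole; 3 ethynyltrimethylsilane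
Product: 4 trimethyl{[(3aR,7aS)-2,2-dimethyl-3a,7a-dihydro-1,3-benzodioxol-4-yl]ethynyl}silane
Conditions: Pd(PPh3)4 (5 mol %), CuI (10 mol %), Et3N, THF, rt, dark
Reagents that add atoms: none
Why: Sonogashira coupling of an alkenyl bromide with a terminal alkyne, a known reaction of halodiene acetonides; the stereocentres are remote (the descriptor at C3a changes only because the priorities change), and the product is kept cold and dilute because such dienes dimerise.

**Step 3**
Reactants: 4 trimethyl{[(3aR,7aS)-2,2-dimethyl-3a,7a-dihydro-1,3-benzodioxol-4-yl]ethynyl}silane; 5 dioxygen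
Product: 6 (1R,2S,6R,7R)-4,4-dimethyl-1-[(trimethylsilyl)ethynyl]-3,5,8,9-tetraoxatricyclo[5.2.2.0^2,6]undec-10-ene (peroxide bridge anti to the dioxolane)
Conditions: O2 (1 atm), hν (visible), tetraphenylporphyrin (cat.), CH2Cl2, −78 °C
Reagents that add atoms: none
Why: The sensitiser transfers energy to 5, and singlet oxygen adds across C1 and C4 of the s-cis-locked diene in a concerted suprafacial [4+2] cycloaddition; the closest known reaction type is the photooxygenation of cyclohexa-3,5-diene-1,2-diol acetonides. Both C–O bonds form in the same event, which closes the 1,2-dioxane ring as the third bridge of a 2,3-dioxabicyclo[2.2.2]oct-5-ene ([4+2] mode of closure). The new stereocentres C1 and C4 are set together, and the only variable is the face. The cis-fused dioxolane and its inward methyl group cover the face that carries the C5/C6 oxygens, so oxygen should enter from the other face and the C4–O bond ends up trans to them. The absolute sense therefore comes from 1 alone, with no external chiral reagent. Regiochemistry is not an issue with a symmetrical dienophile. The selectivity needed is facial, plus chemoselectivity against the silyl alkyne and against ene reaction, which the locked diene geometry and the oxygen-deactivated allylic positions secure. The low temperature suppresses dimerisation of 4 and breakdown of the peroxide.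

**Step 4**
Reactants: 6 (1R,2S,6R,7R)-4,4-dimethyl-1-[(trimethylsilyl)ethynyl]-3,5,8,9-tetraoxatricyclo[5.2.2.0^2,6]undec-10-ene
Product: 7 (3aR,7R,7aS)-7-hydroxy-2,2-dimethyl-7-[(trimethylsilyl)ethynyl]-3a,7a-dihydro-1,3-benzodioxol-4(7H)-one
Conditions: Et3N (cat.), CH2Cl2, 0 °C
Reagents that add atoms: none
Why: Kornblum–DeLaMare rearrangement: the amine removes the bridgehead hydrogen at C1, the weak O–O bond breaks, C1 becomes the ketone and the C4 oxygen is released as the tertiary alcohol. C4 has no hydrogen, so only this regiochemistry is possible, and the C4–O bond set in step 3 is not touched.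

**Step 5**
Reactants: 7 (3aR,7R,7aS)-7-hydroxy-2,2-dimethyl-7-[(trimethylsilyl)ethynyl]-3a,7a-dihydro-1,3-benzodioxol-4(7H)-one
Product: 8 (3aR,7R,7aS)-7-{[tert-butyl(dimethyl)silyl]oxy}-2,2-dimethyl-7-[(trimethylsilyl)ethynyl]-3a,7a-dihydro-1,3-benzodioxol-4(7H)-one
Conditions: TBSOTf, 2,6-lutidine, CH2Cl2, −78 → 0 °C
Reagents that add atoms: tert-butyldimethylsilyl trifluoromethanesulfonate, CC(C)(C)[Si](C)(C)OS(=O)(=O)C(F)(F)F
Why: Silylation of a tertiary propargylic alcohol with a silyl triflate and a hindered pyridine base; the slim alkyne leaves the hydroxyl accessible. The ether is stable to the later aqueous acid and carbonate and blocks retro-alkynylation and epoxide migration.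

**Step 6**
Reactants: 8 (3aR,7R,7aS)-7-{[tert-butyl(dimethyl)silyl]oxy}-2,2-dimethyl-7-[(trimethylsilyl)ethynyl]-3a,7a-dihydro-1,3-benzodioxol-4(7H)-one
Product: 9 (3aR,7R,7aS)-7-{[tert-butyl(dimethyl)silyl]oxy}-5-iodo-2,2-dimethyl-7-[(trimethylsilyl)ethynyl]-3a,7a-dihydro-1,3-benzodioxol-4(7H)-one
Conditions: I2, pyridine, CH2Cl2, rt, dark
Reagents that add atoms: iodine, II
Why: α-Iodination of a cyclic enone by addition of pyridine to C3, iodination of the enolate at C2 and loss of pyridine, a sequence that also works on 4,4-disubstituted cyclohexenones; the alkynylsilane and the ketal are inert.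

**Step 7**
Reactants: 10 (E)-4-methylpent-2-enal; 11 ethyl (E)-4-(diethoxyphosphoryl)but-2-enoate
Product: 12 ethyl (2E,4E,6E)-8-methylnona-2,4,6-trienoate
Conditions: LiN(SiMe3)2, THF, −78 → 0 °C
Reagents that add atoms: none
Why: Vinylogous Horner–Wadsworth–Emmons olefination; the stabilised phosphonate anion should give the new C4=C5 alkene E, and the two existing E alkenes are carried through.

**Step 8**
Reactants: 12 ethyl (2E,4E,6E)-8-methylnona-2,4,6-trienoate
Product: 13 (2E,4E,6E)-8-methylnona-2,4,6-trienamide
Conditions: AlMe3, NH4Cl, toluene, 0 → 50 °C; then aq. HCl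
Reagents that add atoms: ammonium chloride, [NH4+].[Cl-]
Why: Aluminium amide aminolysis of an ester (Weinreb amidation); the chloro(methyl)aluminium amide formed in the flask attacks the ester carbonyl directly, so the triene is left alone.

**Step 9**
Reactants: 9 (3aR,7R,7aS)-7-{[tert-butyl(dimethyl)silyl]oxy}-5-iodo-2,2-dimethyl-7-[(trimethylsilyl)ethynyl]-3a,7a-dihydro-1,3-benzodioxol-4(7H)-one; 13 (2E,4E,6E)-8-methylnona-2,4,6-trienamide
Product: 14 (2E,4E,6E)-N-[(3aR,7R,7aS)-7-{[tert-butyl(dimethyl)silyl]oxy}-2,2-dimethyl-4-oxo-7-[(trimethylsilyl)ethynyl]-3a,4,7,7a-tetrahydro-1,3-benzodioxol-5-yl]-8-methylnona-2,4,6-trienamide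
Conditions: CuI (10 mol %), MeNHCH2CH2NHMe (20 mol %), K3PO4 (anhydrous), toluene, 50 °C
Reagents that add atoms: none
Why: Copper-catalysed amidation of an alkenyl iodide with a primary amide (Goldberg-type C–N coupling), a known reaction of 2-iodoenones. A dry, heterogeneous phosphate base in toluene is chosen so that the C(sp)–Si bond and the ketone with its β-oxygen are not attacked.

**Step 10**
Reactants: 14 (2E,4E,6E)-N-[(3aR,7R,7aS)-7-{[tert-butyl(dimethyl)silyl]oxy}-2,2-dimethyl-4-oxo-7-[(trimethylsilyl)ethynyl]-3a,4,7,7a-tetrahydro-1,3-benzodioxol-5-yl]-8-methylnona-2,4,6-trienamide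
Product: 15 (2E,4E,6E)-N-[(3R,4S,5R)-3-{[tert-butyl(dimethyl)silyl]oxy}-4,5-dihydroxy-6-oxo-3-[(trimethylsilyl)ethynyl]cyclohex-1-en-1-yl]-8-methylnona-2,4,6-trienamide
Conditions: CF3CO2H/H2O (10:1), CH2Cl2, 0 °C
Reagents that add atoms: none
Why: Acid hydrolysis of an isopropylidene ketal; the C–O bonds at C5 and C6 are not broken, so both centres keep their configuration. The tertiary silyl ether, the alkynylsilane and the enamide should be stable to cold aqueous acid.

**Step 11**
Reactants: 15 (2E,4E,6E)-N-[(3R,4S,5R)-3-{[tert-butyl(dimethyl)silyl]oxy}-4,5-dihydroxy-6-oxo-3-[(trimethylsilyl)ethynyl]cyclohex-1-en-1-yl]-8-methylnona-2,4,6-trienamide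
Product: 18 (2E,4E,6E)-N-[(1R,5R,6S)-5-{[tert-butyl(dimethyl)silyl]oxy}-5-ethynyl-2-oxo-7-oxabicyclo[4.1.0]hept-3-en-3-yl]-8-methylnona-2,4,6-trienamide, via cyclic methyl orthoacetate 16 (not isolated), via trans-bromoacetate 17 (not isolated)
Conditions: a) MeC(OMe)3, PPTS (cat.), CH2Cl2, rt, evaporate; b) AcBr, CH2Cl2, 0 °C, evaporate; c) K2CO3, MeOH, 0 °C → rt
Reagents that add atoms: none
Why: Orthoester/acetoxonium route from a 1,2-diol to an epoxide: acetyl bromide turns 16 into a dioxolanylium ion, which bromide opens by SN2 at C6 (activated by the ketone, whereas C5 is neopentyl-like) to give 17 with inversion. Carbonate in methanol removes the acetate, and the C5 alkoxide displaces bromide with a second inversion at C6 (intramolecular Williamson closure), so the epoxide oxygen stays on the face of the original diol, anti to the C4 oxygen. The same medium cleaves the C(sp)–SiMe3 bond and frees the alkyne.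

**Step 12**
Reactants: 18 (2E,4E,6E)-N-[(1R,5R,6S)-5-{[tert-butyl(dimethyl)silyl]oxy}-5-ethynyl-2-oxo-7-oxabicyclo[4.1.0]hept-3-en-3-yl]-8-methylnona-2,4,6-trienamide
Product: 19 (2E,4E,6E)-N-[(1R,5R,6S)-5-ethynyl-5-hydroxy-2-oxo-7-oxabicyclo[4.1.0]hept-3-en-3-yl]-8-methylnona-2,4,6-trienamide
Conditions: HF·pyridine, pyridine, THF, 0 °C → rt
Reagents that add atoms: none
Why: Fluoride cleavage of a silyl ether under buffered, non-basic conditions, so that no alkoxide is generated next to the epoxide; the electron-poor tertiary propargylic oxygen is a good leaving group on silicon. The step precedes the introduction of tin because HF would protodestannylate an alkenylstannane.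

**Step 13**
Reactants: 19 (2E,4E,6E)-N-[(1R,5R,6S)-5-ethynyl-5-hydroxy-2-oxo-7-oxabicyclo[4.1.0]hept-3-en-3-yl]-8-methylnona-2,4,6-trienamide
Product: 20 (2E,4E,6E)-N-[(1R,5R,6S)-5-hydroxy-2-oxo-5-[(E)-2-(tributylstannyl)ethenyl]-7-oxabicyclo[4.1.0]hept-3-en-3-yl]-8-methylnona-2,4,6-trienamide
Conditions: PdCl2(PPh3)2 (3 mol %), Bu3SnH (1.2 equiv, slow addition), THF, 0 °C
Reagents that add atoms: tributyltin hydride, CCCC[SnH](CCCC)CCCC
Why: Palladium-catalysed hydrostannation of a terminal alkyne; syn addition of Sn–H gives the E alkene, and the fully substituted propargylic carbon should steer tin to the terminal carbon. The alkyne is expected to react well before the hindered, amide-substituted enone.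

**Step 14**
Reactants: 21 cyclopentane-1,3-dione
Product: 22 2-(hydroxyimino)cyclopentane-1,3-dione
Conditions: NaNO2, aq. HCl, 0 °C
Reagents that add atoms: sodium nitrite, [Na+].[O-]N=O
Why: Nitrosation of the active methylene of a 1,3-dione; the C-nitroso compound tautomerises to the oxime.

**Step 15**
Reactants: 22 2-(hydroxyimino)cyclopentane-1,3-dione
Product: 23 2-amino-3-hydroxycyclopent-2-en-1-one hydrochloride
Conditions: H2 (1 atm), 10% Pd/C, HCl, EtOH, rt
Reagents that add atoms: hydrogen chloride, Cl
Why: Catalytic hydrogenation of an α-oximino dicarbonyl compound to the amine, trapped as its hydrochloride because the free aminodione condenses with itself.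

**Step 16**
Reactants: 24 potassium (1E,3E)-5-oxopenta-1,3-dien-1-olate (glutaconaldehyde potassium salt)
Product: 25 (2E,4E)-5-bromopenta-2,4-dienal
Conditions: PPh3, Br2, CH2Cl2, 0 °C → rt
Reagents that add atoms: bromine, BrBr
Why: Deoxybromination of a vinylogous formate enolate by dibromotriphenylphosphorane (O-phosphonium formation, then addition–elimination of bromide); the conjugated E,E bromodienal is the stable isomer.

**Step 17**
Reactants: 25 (2E,4E)-5-bromopenta-2,4-dienal
Product: 26 (2E,4E)-5-bromopenta-2,4-dienoic acid
Conditions: NaClO2, NaH2PO4, 2-methylbut-2-ene, tBuOH/H2O, 0 °C → rt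
Reagents that add atoms: sodium chlorite, [Na+].[O-]Cl=O
Why: Pinnick oxidation of an unsaturated aldehyde to the acid; the alkene scavenger removes hypochlorous acid, so the bromodiene is not touched.

**Step 18**
Reactants: 26 (2E,4E)-5-bromopenta-2,4-dienoic acid; 23 2-amino-3-hydroxycyclopent-2-en-1-one hydrochloride
Product: 28 (2E,4E)-5-bromo-N-(2-hydroxy-5-oxocyclopent-1-en-1-yl)penta-2,4-dienamide, via acid chloride 27 (not isolated)
Conditions: a) (COCl)2, DMF (cat.), CH2Cl2, 0 °C → rt, evaporate; b) 23, Et3N, CH2Cl2/DMF, 0 °C → rt
Reagents that add atoms: none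
Why: Acid chloride formation and N-acylation of the amine freed from its salt; any O-acylated enol ester should pass its acyl group on to nitrogen, so the amide is the final product.

**Step 19**
Reactants: 20 (2E,4E,6E)-N-[(1R,5R,6S)-5-hydroxy-2-oxo-5-[(E)-2-(tributylstannyl)ethenyl]-7-oxabicyclo[4.1.0]hept-3-en-3-yl]-8-methylnona-2,4,6-trienamide; 28 (2E,4E)-5-bromo-N-(2-hydroxy-5-oxocyclopent-1-en-1-yl)penta-2,4-dienamide
Product: 29 (2E,4E,6E)-N-[(1R,5S,6S)-5-hydroxy-5-{(1E,3E,5E)-7-[(2-hydroxy-5-oxocyclopent-1-en-1-yl)amino]-7-oxohepta-1,3,5-trien-1-yl}-2-oxo-7-oxabicyclo[4.1.0]hept-3-en-3-yl]-8-methylnona-2,4,6-trienamide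
Conditions: Pd2(dba)3 (5 mol %), AsPh3 (40 mol %), DMF, rt, dark
Reagents that add atoms: none
Why: Stille coupling of an alkenylstannane with an alkenyl bromide; both partners should react with retention of their E geometry. No base is needed, and the weakly bound arsine ligand allows transmetallation at room temperature, so the free tertiary alcohol, the epoxy ketone and the acidic enol should remain intact.

## Compound list

1 | (1S,2S)-3-bromocyclohexa-3,5-diene-1,2-diol | C1=CC=C(Br)[C@@H](O)[C@H]1O | starting material
2 | (3aS,7aS)-4-bromo-2,2-dimethyl-3a,7a-dihydro-1,3-benzodioxole | C1=CC=C(Br)[C@H]2OC(C)(C)O[C@@H]12 | intermediate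
3 | ethynyltrimethylsilane | C#C[Si](C)(C)C | starting material
4 | trimethyl{[(3aR,7aS)-2,2-dimethyl-3a,7a-dihydro-1,3-benzodioxol-4-yl]ethynyl}silane | C1=CC=C(C#C[Si](C)(C)C)[C@H]2OC(C)(C)O[C@@H]12 | intermediate
5 | dioxygen | O=O | starting material
6 | (1R,2S,6R,7R)-4,4-dimethyl-1-[(trimethylsilyl)ethynyl]-3,5,8,9-tetraoxatricyclo[5.2.2.0^2,6]undec-10-ene, peroxide bridge anti to the dioxolane | C1=C[C@]2(C#C[Si](C)(C)C)OO[C@H]1[C@@H]1OC(C)(C)O[C@H]21 | intermediate
7 | (3aR,7R,7aS)-7-hydroxy-2,2-dimethyl-7-[(trimethylsilyl)ethynyl]-3a,7a-dihydro-1,3-benzodioxol-4(7H)-one | O=C1C=C[C@@](O)(C#C[Si](C)(C)C)[C@H]2OC(C)(C)O[C@@H]12 | intermediate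
8 | (3aR,7R,7aS)-7-{[tert-butyl(dimethyl)silyl]oxy}-2,2-dimethyl-7-[(trimethylsilyl)ethynyl]-3a,7a-dihydro-1,3-benzodioxol-4(7H)-one | O=C1C=C[C@@](O[Si](C)(C)C(C)(C)C)(C#C[Si](C)(C)C)[C@H]2OC(C)(C)O[C@@H]12 | intermediate
9 | (3aR,7R,7aS)-7-{[tert-butyl(dimethyl)silyl]oxy}-5-iodo-2,2-dimethyl-7-[(trimethylsilyl)ethynyl]-3a,7a-dihydro-1,3-benzodioxol-4(7H)-one | O=C1C(I)=C[C@@](O[Si](C)(C)C(C)(C)C)(C#C[Si](C)(C)C)[C@H]2OC(C)(C)O[C@@H]12 | intermediate
10 | (E)-4-methylpent-2-enal | CC(C)/C=C/C=O | starting material
11 | ethyl (E)-4-(diethoxyphosphoryl)but-2-enoate | CCOC(=O)/C=C/CP(=O)(OCC)OCC | starting material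
12 | ethyl (2E,4E,6E)-8-methylnona-2,4,6-trienoate | CC(C)/C=C/C=C/C=C/C(=O)OCC | intermediate
13 | (2E,4E,6E)-8-methylnona-2,4,6-trienamide | CC(C)/C=C/C=C/C=C/C(N)=O | intermediate
14 | (2E,4E,6E)-N-[(3aR,7R,7aS)-7-{[tert-butyl(dimethyl)silyl]oxy}-2,2-dimethyl-4-oxo-7-[(trimethylsilyl)ethynyl]-3a,4,7,7a-tetrahydro-1,3-benzodioxol-5-yl]-8-methylnona-2,4,6-trienamide | CC(C)/C=C/C=C/C=C/C(=O)NC1=C[C@@](O[Si](C)(C)C(C)(C)C)(C#C[Si](C)(C)C)[C@H]2OC(C)(C)O[C@H]2C1=O | intermediate
15 | (2E,4E,6E)-N-[(3R,4S,5R)-3-{[tert-butyl(dimethyl)silyl]oxy}-4,5-dihydroxy-6-oxo-3-[(trimethylsilyl)ethynyl]cyclohex-1-en-1-yl]-8-methylnona-2,4,6-trienamide | CC(C)/C=C/C=C/C=C/C(=O)NC1=C[C@@](O[Si](C)(C)C(C)(C)C)(C#C[Si](C)(C)C)[C@@H](O)[C@@H](O)C1=O | intermediate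
16 | cyclic methyl orthoacetate (2-methoxy-2-methyl-1,3-dioxolane) of 15 across the C5 and C6 oxygens, both epimers at the orthoester carbon | CC(C)/C=C/C=C/C=C/C(=O)NC1=C[C@@](O[Si](C)(C)C(C)(C)C)(C#C[Si](C)(C)C)[C@H]2OC(C)(OC)O[C@H]2C1=O | intermediate
17 | (2E,4E,6E)-N-[(3R,4R,5S)-4-acetoxy-5-bromo-3-{[tert-butyl(dimethyl)silyl]oxy}-6-oxo-3-[(trimethylsilyl)ethynyl]cyclohex-1-en-1-yl]-8-methylnona-2,4,6-trienamide (bromine at C6 on the face of the silyloxy group, acetoxy at C5 on the other face) | CC(C)/C=C/C=C/C=C/C(=O)NC1=C[C@@](O[Si](C)(C)C(C)(C)C)(C#C[Si](C)(C)C)[C@@H](OC(C)=O)[C@H](Br)C1=O | intermediate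
18 | (2E,4E,6E)-N-[(1R,5R,6S)-5-{[tert-butyl(dimethyl)silyl]oxy}-5-ethynyl-2-oxo-7-oxabicyclo[4.1.0]hept-3-en-3-yl]-8-methylnona-2,4,6-trienamide | CC(C)/C=C/C=C/C=C/C(=O)NC1=C[C@@](O[Si](C)(C)C(C)(C)C)(C#C)[C@H]2O[C@H]2C1=O | intermediate
19 | (2E,4E,6E)-N-[(1R,5R,6S)-5-ethynyl-5-hydroxy-2-oxo-7-oxabicyclo[4.1.0]hept-3-en-3-yl]-8-methylnona-2,4,6-trienamide | CC(C)/C=C/C=C/C=C/C(=O)NC1=C[C@@](O)(C#C)[C@H]2O[C@H]2C1=O | intermediate
20 | (2E,4E,6E)-N-[(1R,5R,6S)-5-hydroxy-2-oxo-5-[(E)-2-(tributylstannyl)ethenyl]-7-oxabicyclo[4.1.0]hept-3-en-3-yl]-8-methylnona-2,4,6-trienamide | CC(C)/C=C/C=C/C=C/C(=O)NC1=C[C@@](O)(/C=C/[Sn](CCCC)(CCCC)CCCC)[C@H]2O[C@H]2C1=O | intermediate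
21 | cyclopentane-1,3-dione | O=C1CCC(=O)C1 | starting material
22 | 2-(hydroxyimino)cyclopentane-1,3-dione | O=C1CCC(=O)C1=NO | intermediate
23 | 2-amino-3-hydroxycyclopent-2-en-1-one hydrochloride | Cl.NC1=C(O)CCC1=O | intermediate
24 | potassium (1E,3E)-5-oxopenta-1,3-dien-1-olate (glutaconaldehyde potassium salt) | [K+].[O-]/C=C/C=C/C=O | starting material
25 | (2E,4E)-5-bromopenta-2,4-dienal | O=C/C=C/C=C/Br | intermediate
26 | (2E,4E)-5-bromopenta-2,4-dienoic acid | OC(=O)/C=C/C=C/Br | intermediate
27 | (2E,4E)-5-bromopenta-2,4-dienoyl chloride | ClC(=O)/C=C/C=C/Br | intermediate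
28 | (2E,4E)-5-bromo-N-(2-hydroxy-5-oxocyclopent-1-en-1-yl)penta-2,4-dienamide | O=C(/C=C/C=C/Br)NC1=C(O)CCC1=O | intermediate
29 | (2E,4E,6E)-N-[(1R,5S,6S)-5-hydroxy-5-{(1E,3E,5E)-7-[(2-hydroxy-5-oxocyclopent-1-en-1-yl)amino]-7-oxohepta-1,3,5-trien-1-yl}-2-oxo-7-oxabicyclo[4.1.0]hept-3-en-3-yl]-8-methylnona-2,4,6-trienamide | CC(C)/C=C/C=C/C=C/C(=O)NC1=C[C@@](O)(/C=C/C=C/C=C/C(=O)NC2=C(O)CCC2=O)[C@H]2O[C@H]2C1=O | target

## Step count and least certain steps

Total step count: 19. Longest linear sequence: 12 steps (steps 1–6, 9–13 and 19).

**Step 3 (key step).** The most likely failure is loss of the diene by thermal Diels–Alder dimerisation before it meets singlet oxygen, because the cis-fused dioxolane locks it s-cis. The conjugated silyl alkyne also makes the diene less electron-rich than a simple halodiene, so the oxygenation is slower and long irradiation may let the sensitiser break the O–O bond of 6. The fallback changes the order in which the precursor is built, so that the acetonide is never stored. It sets out from 1: Sonogashira coupling with 3 on the unprotected diol, which does not dimerise, gives (1S,2R)-3-[(trimethylsilyl)ethynyl]cyclohexa-3,5-diene-1,2-diol F1. Acetonide formation at 0 °C then comes back to the route at 4 as a cold, dilute solution that is irradiated at once.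

**Step 9.** The most likely failure is base-induced loss of the trimethylsilyl group from the alkyne, followed by copper acetylide side reactions. A slow coupling would also leave the ketone long enough in base to expel the C5 oxygen by β-elimination. The fallback gives up the one-pot unmasking for a sturdier alkynylsilane and sets out from 2.
- Sonogashira coupling with triisopropylsilylacetylene gives the triisopropylsilyl enyne F2.
- The same oxygenation, rearrangement, silylation and iodination give the endoperoxide F3, the hydroxy enone F4, the silyl ether F5 and the iodo enone F6.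
- Amidation with 13, now free to use a stronger base or more heat, gives the enamide F7, and hydrolysis gives the diol F8.
- Passage through the orthoester F9 and the bromoacetate F10 gives the epoxide F11, whose C–Si bond survives the carbonate.
- Bu4NF buffered with AcOH then removes both silicon groups and the route is rejoined at 19.

**Step 11.** The most likely failure is enolisation of the α-bromo ketone in the carbonate/methanol stage, in competition with ring closure. This would lead to epimerisation at C6 or to loss of the C5 acetate by elimination; acetyl bromide may also attack the enamide. The fallback replaces the acetoxonium route by a discrete sulfonate displacement and sets out from 15. The less hindered C6 hydroxyl is converted with Tf2O/2,6-lutidine at −78 °C into the α-keto triflate F12. LiBr displaces it with inversion to give the trans bromohydrin F13. K2CO3/MeOH then closes the epoxide, removes the alkynyl silyl group and comes back at 18.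

**Step 13.** The most likely failure is delivery of tin to the inner alkyne carbon, together with reduction of the enone or reductive opening of the epoxy ketone by the palladium hydride/tin hydride system. The fallback forms the C–C bond first and sets the alkene geometry afterwards, without a tin hydride. It sets out from 19: Sonogashira coupling with 28 gives the dienyne F14. Ruthenium-catalysed trans-hydrosilylation ([Cp*Ru(MeCN)3]PF6, BnMe2SiH) gives the alkenylsilane F15. Protodesilylation (AgF, THF/MeOH/H2O) then comes back at 29 with the E alkene.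

**Step 19.** The most likely failure is protonation of the alkenylstannane by the acidic enol of 28 (protodestannylation), with erosion of triene geometry on palladium or in light as a second concern. The fallback couples a non-enolic partner and forms the amide last. It sets out from 20: Stille coupling with 26, used as its ammonium carboxylate (iPr2NEt), gives the trienoic acid F16. Condensation with 23 (EDC·HCl, HOBt, iPr2NEt, DMF) comes back at 29.

## Further compounds

F1 | step 3 | (1S,2R)-3-[(trimethylsilyl)ethynyl]cyclohexa-3,5-diene-1,2-diol | C1=CC=C(C#C[Si](C)(C)C)[C@@H](O)[C@H]1O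
F2 | step 9 | triisopropyl{[(3aR,7aS)-2,2-dimethyl-3a,7a-dihydro-1,3-benzodioxol-4-yl]ethynyl}silane | C1=CC=C(C#C[Si](C(C)C)(C(C)C)C(C)C)[C@H]2OC(C)(C)O[C@@H]12
F3 | step 9 | triisopropylsilyl analogue of endoperoxide 6 | C1=C[C@]2(C#C[Si](C(C)C)(C(C)C)C(C)C)OO[C@H]1[C@@H]1OC(C)(C)O[C@H]21
F4 | step 9 | triisopropylsilyl analogue of hydroxy enone 7 | O=C1C=C[C@@](O)(C#C[Si](C(C)C)(C(C)C)C(C)C)[C@H]2OC(C)(C)O[C@@H]12
F5 | step 9 | triisopropylsilyl analogue of silyl ether 8 | O=C1C=C[C@@](O[Si](C)(C)C(C)(C)C)(C#C[Si](C(C)C)(C(C)C)C(C)C)[C@H]2OC(C)(C)O[C@@H]12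
F6 | step 9 | triisopropylsilyl analogue of iodo enone 9 | O=C1C(I)=C[C@@](O[Si](C)(C)C(C)(C)C)(C#C[Si](C(C)C)(C(C)C)C(C)C)[C@H]2OC(C)(C)O[C@@H]12
F7 | step 9 | triisopropylsilyl analogue of enamide 14 | CC(C)/C=C/C=C/C=C/C(=O)NC1=C[C@@](O[Si](C)(C)C(C)(C)C)(C#C[Si](C(C)C)(C(C)C)C(C)C)[C@H]2OC(C)(C)O[C@H]2C1=O
F8 | step 9 | triisopropylsilyl analogue of diol 15 | CC(C)/C=C/C=C/C=C/C(=O)NC1=C[C@@](O[Si](C)(C)C(C)(C)C)(C#C[Si](C(C)C)(C(C)C)C(C)C)[C@@H](O)[C@@H](O)C1=O
F9 | step 9 | triisopropylsilyl analogue of orthoester 16 | CC(C)/C=C/C=C/C=C/C(=O)NC1=C[C@@](O[Si](C)(C)C(C)(C)C)(C#C[Si](C(C)C)(C(C)C)C(C)C)[C@H]2OC(C)(OC)O[C@H]2C1=O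
F10 | step 9 | triisopropylsilyl analogue of bromoacetate 17 | CC(C)/C=C/C=C/C=C/C(=O)NC1=C[C@@](O[Si](C)(C)C(C)(C)C)(C#C[Si](C(C)C)(C(C)C)C(C)C)[C@@H](OC(C)=O)[C@H](Br)C1=O
F11 | step 9 | (2E,4E,6E)-N-[(1R,5R,6S)-5-{[tert-butyl(dimethyl)silyl]oxy}-2-oxo-5-[(triisopropylsilyl)ethynyl]-7-oxabicyclo[4.1.0]hept-3-en-3-yl]-8-methylnona-2,4,6-trienamide | CC(C)/C=C/C=C/C=C/C(=O)NC1=C[C@@](O[Si](C)(C)C(C)(C)C)(C#C[Si](C(C)C)(C(C)C)C(C)C)[C@H]2O[C@H]2C1=O
F12 | step 11 | C6 trifluoromethanesulfonate of diol 15 (C5 hydroxyl free) | CC(C)/C=C/C=C/C=C/C(=O)NC1=C[C@@](O[Si](C)(C)C(C)(C)C)(C#C[Si](C)(C)C)[C@@H](O)[C@@H](OS(=O)(=O)C(F)(F)F)C1=O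
F13 | step 11 | trans bromohydrin (C6 bromine on the face of the silyloxy group, C5 hydroxyl on the other face) | CC(C)/C=C/C=C/C=C/C(=O)NC1=C[C@@](O[Si](C)(C)C(C)(C)C)(C#C[Si](C)(C)C)[C@@H](O)[C@H](Br)C1=O
F14 | step 13 | dienyne from 19 and 28 (lower chain with a C≡C bond in place of the first alkene) | CC(C)/C=C/C=C/C=C/C(=O)NC1=C[C@@](O)(C#C/C=C/C=C/C(=O)NC2=C(O)CCC2=O)[C@H]2O[C@H]2C1=O
F15 | step 13 | alkenylsilane from trans-hydrosilylation of F14 (benzyldimethylsilyl on the second chain carbon, cis to the ring) | CC(C)/C=C/C=C/C=C/C(=O)NC1=C[C@@](O)(/C=C(\[Si](C)(C)Cc3ccccc3)/C=C/C=C/C(=O)NC2=C(O)CCC2=O)[C@H]2O[C@H]2C1=O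
F16 | step 19 | (2E,4E,6E)-7-[(1S,5R,6S)-1-hydroxy-3-{[(2E,4E,6E)-8-methylnona-2,4,6-trienoyl]amino}-4-oxo-7-oxabicyclo[4.1.0]hept-2-en-1-yl]hepta-2,4,6-trienoic acid (same ring configuration as in 29) | CC(C)/C=C/C=C/C=C/C(=O)NC1=C[C@@](O)(/C=C/C=C/C=C/C(O)=O)[C@H]2O[C@H]2C1=O
A1 | alternative 1 | methyl 5-amino-4-oxopentanoate hydrochloride | Cl.COC(=O)CCC(=O)CN
A2 | alternative 1 | methyl 5-{[(2E,4E)-5-bromopenta-2,4-dienoyl]amino}-4-oxopentanoate | COC(=O)CCC(=O)CNC(=O)/C=C/C=C/Br
A3 | alternative 1 | (2E,4E)-5-bromo-N-(2-hydroxy-5-oxocyclopent-1-en-1-yl)penta-2,4-dienamide | O=C(/C=C/C=C/Br)NC1=C(O)CCC1=O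
A4 | alternative 2 | (Z)-configured acyclic chloromethyl ketone aldehyde with the quaternary triethylsilyloxy, triisopropylsilylethynyl carbinol | ClCC(=O)/C=C\[C@@](O[Si](CC)(CC)CC)(C#C[Si](C(C)C)(C(C)C)C(C)C)C=O
A5 | alternative 2 | 4-alkynyl epoxyquinol triethylsilyl ether (5-(triethylsilyloxy)-5-[(triisopropylsilyl)ethynyl]-7-oxabicyclo[4.1.0]hept-3-en-2-one) | O=C1C=C[C@@](O[Si](CC)(CC)CC)(C#C[Si](C(C)C)(C(C)C)C(C)C)[C@H]2O[C@H]21
A6 | alternative 3 | 4,4-dimethoxycyclohexa-2,5-dien-1-one | COC1(OC)C=CC(=O)C=C1
A7 | alternative 3 | cyclopenta-1,3-diene | C1=CCC=C1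
A8 | alternative 3 | endo norbornene-fused enone dimethyl ketal | COC1(OC)C=CC(=O)[C@H]2[C@H]3C=C[C@H](C3)[C@@H]12
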